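**Retrosynthetic overview**

- The laurate is cleaved at O10, and C10–C11 is disconnected to a non-8-enyl Grignard reagent and an oxolane-2-carbaldehyde (C10), with the ring oxygen as chelating group.
- The oxolane (C6–C7–C8–C9–O) is opened at O9–C6 to a cis-6,7-epoxide bearing the free C9 hydroxyl (5-endo closure in the forward sense).
- The strategy rests on this feature: the C9 oxygen and the C7 hydroxyl are 1,3-syn across C8, and the C6–O and C7–O bonds have the pattern of an anti addition to a Z C6=C7 alkene. A tert-butyl carbonate on O9 therefore relays the C9 configuration to C7 and C6 by iodocyclisation.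
- The Z-homoallylic carbonate comes from (R)-benzyl glycidyl ether and hept-1-yne.
- Ring order: temporary 1,3-dioxan-2-one (step 4), then oxirane (step 5), then the oxolane (step 6), the only ring of the target.

Key step: step 4

Remark on the chemistry (numbering): chain carbons are numbered C1 (pentyl end) to C19 (vinyl end); O7, O9 and O10 are the oxygens on those carbons; the target is (6S,7S,9R,10R).

**Route**

Step 1
Reactants: 1 (R)-benzyl glycidyl ether; 2 hept-1-yne
Product: 4 (2R)-1-(benzyloxy)dec-4-yn-2-ol, via hept-1-ynyllithium 3 (not isolated)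
Conditions: n-BuLi, THF, −78 °C; BF3·OEt2, −78 °C; then 1; aq. NH4Cl
Reagents that add atoms: none
Why: Yamaguchi–Hirao alkynylation: the acetylide opens the BF3-activated epoxide at the unsubstituted carbon in an SN2 manner, so the C9 stereocentre of 1 is carried over untouched as (R).

Step 2
Reactants: 4 (2R)-1-(benzyloxy)dec-4-yn-2-ol
Product: 5 (2R,4Z)-1-(benzyloxy)dec-4-en-2-ol
Conditions: H2 (1 atm), Pd/CaCO3 poisoned with Pb(OAc)2, quinoline, EtOAc/hexane, rt
Reagents that add atoms: none
Why: Lindlar semihydrogenation delivers H2 syn on the poisoned Pd surface and should stop at the Z C6=C7 alkene without cleaving the benzyl ether.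

Step 3
Reactants: 5 (2R,4Z)-1-(benzyloxy)dec-4-en-2-ol
Product: 6 (2R,4Z)-1-(benzyloxy)dec-4-en-2-yl tert-butyl carbonate
Conditions: Boc2O, DMAP (cat.), MeCN, rt
Reagents that add atoms: di-tert-butyl dicarbonate, CC(C)(C)OC(=O)OC(=O)OC(C)(C)C
Why: DMAP-catalysed acyl transfer to the secondary alcohol installs the carbonate tether on O9 without touching the stereocentre.

Step 4
Reactants: 6 (2R,4Z)-1-(benzyloxy)dec-4-en-2-yl tert-butyl carbonate
Product: 8 (4R,6S)-4-[(benzyloxy)methyl]-6-[(1S)-1-iodohexyl]-1,3-dioxan-2-one, via tert-butoxydioxanylium bromide 7 (not isolated)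
Conditions: IBr (1.0 M in CH2Cl2), toluene, −85 °C; aq. Na2S2O3/NaHCO3
Reagents that add atoms: iodine monobromide, IBr
Why: IBr adds reversibly to the Z C6=C7 alkene and the carbonate carbonyl oxygen opens the iodonium at C7 anti to iodine, giving the 2-tert-butoxy-1,3-dioxan-2-ylium ion 7, which loses its tert-butyl group to bromide. The closest known reaction type is the Bartlett iodocarbonate cyclisation of homoallylic tert-butyl carbonates in its low-temperature IBr variant. The 1,3-dioxan-2-one ring closes in the 6-exo mode, with C6–I left outside the ring; 7-endo attack at C6 should not compete. C7 is set by 1,3-induction from C9 through a chair-like transition state with the benzyloxymethyl group equatorial and the alkene held equatorial by the allylic 1,3-strain of its Z substituent, which gives the 4,6-cis (1,3-syn) carbonate; C6 is set as (S) by the stereospecific anti addition to the Z alkene. The step needs syn over anti facial selectivity and attack by the carbonate in preference to the C10 benzyl ether oxygen; the first is secured by the equatorial chair at low temperature, the second by the more nucleophilic carbonyl oxygen and the irreversible loss of tert-butyl.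

Step 5
Reactants: 8 (4R,6S)-4-[(benzyloxy)methyl]-6-[(1S)-1-iodohexyl]-1,3-dioxan-2-one
Product: 10 (2R)-1-(benzyloxy)-3-[(2S,3R)-3-pentyloxiran-2-yl]propan-2-ol, via iodo diol 9 (not isolated)
Conditions: K2CO3, MeOH, 0 °C to rt
Reagents that add atoms: none
Why: Methanolysis of the cyclic carbonate frees the C7 alkoxide, which displaces the antiperiplanar iodide at C6 with inversion (3-exo-tet Williamson closure) to give the cis-epoxide syn to the C9 hydroxyl, faster than any 5-exo attack by O9.

Step 6
Reactants: 10 (2R)-1-(benzyloxy)-3-[(2S,3R)-3-pentyloxiran-2-yl]propan-2-ol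
Product: 11 (2S,3S,5R)-5-[(benzyloxy)methyl]-2-pentyloxolan-3-ol
Conditions: CSA (cat.), CH2Cl2, 0 °C to rt
Reagents that add atoms: none
Why: Acid-catalysed 5-endo opening of a 3,4-epoxy alcohol: O9 attacks the protonated epoxide at C6 with inversion (the 4-exo alternative at C7 would give a strained oxetane), so O9 ends where iodine stood, with pentyl cis to the C7 hydroxyl and trans to the C9 substituent.

Step 7
Reactants: 11 (2S,3S,5R)-5-[(benzyloxy)methyl]-2-pentyloxolan-3-ol
Product: 12 tert-butyl({(2S,3S,5R)-5-[(benzyloxy)methyl]-2-pentyloxolan-3-yl}oxy)dimethylsilane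
Conditions: TBSOTf, 2,6-lutidine, CH2Cl2, −78 to 0 °C
Reagents that add atoms: tert-butyldimethylsilyl trifluoromethanesulfonate, CC(C)(C)[Si](C)(C)OS(=O)(=O)C(F)(F)F
Why: Silylation of the hindered C7 hydroxyl with the silyl triflate and a non-nucleophilic base keeps O7 masked, so that only O10 is acylated later.

Step 8
Reactants: 12 tert-butyl({(2S,3S,5R)-5-[(benzyloxy)methyl]-2-pentyloxolan-3-yl}oxy)dimethylsilane
Product: 13 [(2R,4S,5S)-4-{[tert-butyl(dimethyl)silyl]oxy}-5-pentyloxolan-2-yl]methanol
Conditions: H2 (1 atm), Pd(OH)2/C, EtOAc, rt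
Reagents that add atoms: none
Why: Hydrogenolysis of the benzylic C–O bond is placed here because no alkene is present yet; the silyl ether and the oxolane are inert in EtOAc.

Step 9
Reactants: 13 [(2R,4S,5S)-4-{[tert-butyl(dimethyl)silyl]oxy}-5-pentyloxolan-2-yl]methanol
Product: 14 (2R,4S,5S)-4-{[tert-butyl(dimethyl)silyl]oxy}-5-pentyloxolane-2-carbaldehyde
Conditions: Dess–Martin periodinane, CH2Cl2, 0 °C to rt; used crude at once
Reagents that add atoms: none
Why: Dess–Martin oxidation stops at the aldehyde under neutral, non-enolising conditions, so C9 should not epimerise.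

Step 10
Reactants: 15 9-bromonon-1-ene
Product: 16 non-8-en-1-ylmagnesium bromide (solution in Et2O, used directly)
Conditions: Mg turnings, I2 (crystal), Et2O, reflux
Reagents that add atoms: magnesium, [Mg]
Why: Grignard formation by insertion of Mg into the primary C–Br bond; the remote terminal alkene does not interfere.

Step 11
Reactants: 14 (2R,4S,5S)-4-{[tert-butyl(dimethyl)silyl]oxy}-5-pentyloxolane-2-carbaldehyde; 16 non-8-en-1-ylmagnesium bromide
Product: 17 (1R)-1-[(2R,4S,5S)-4-{[tert-butyl(dimethyl)silyl]oxy}-5-pentyloxolan-2-yl]dec-9-en-1-ol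
Conditions: MgBr2·OEt2, CH2Cl2, −78 °C; then 16 in Et2O, −78 °C; aq. NH4Cl
Reagents that add atoms: none
Why: Cram-chelate addition: Mg bridges the aldehyde oxygen and the ring oxygen, holding O=C10–C9–O9 syn-periplanar, and the Grignard reagent attacks the face flanked by the C9 hydrogen and not by C8, which should set C10 as (R), threo to C9.

Step 12
Reactants: 17 (1R)-1-[(2R,4S,5S)-4-{[tert-butyl(dimethyl)silyl]oxy}-5-pentyloxolan-2-yl]dec-9-en-1-ol; 18 dodecanoyl chloride (lauroyl chloride)
Product: 19 (1R)-1-[(2R,4S,5S)-4-{[tert-butyl(dimethyl)silyl]oxy}-5-pentyloxolan-2-yl]dec-9-en-1-yl dodecanoate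
Conditions: Et3N, DMAP (cat.), CH2Cl2, 0 °C to rt
Reagents that add atoms: none
Why: DMAP-catalysed acylation through the acylpyridinium ion esterifies the only free hydroxyl (O10) with retention at C10.

Step 13
Reactants: 19 (1R)-1-[(2R,4S,5S)-4-{[tert-butyl(dimethyl)silyl]oxy}-5-pentyloxolan-2-yl]dec-9-en-1-yl dodecanoate
Product: 20 (1R)-1-[(2R,4S,5S)-4-hydroxy-5-pentyloxolan-2-yl]dec-9-en-1-yl dodecanoate (CNP0219213.1)
Conditions: HF·pyridine, pyridine/THF, 0 °C to rt
Reagents that add atoms: none
Why: Fluoride-driven Si–O cleavage under buffered, non-basic conditions leaves the laurate and the terminal alkene alone; acyl migration to O7 is not expected because O7 is trans to the C9 side chain.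

**Compound list**

1 | (R)-benzyl glycidyl ether, (2R)-2-[(benzyloxy)methyl]oxirane | C1O[C@H]1COCc1ccccc1 | starting material
2 | hept-1-yne | CCCCCC#C | starting material
3 | hept-1-yn-1-yllithium | [Li]C#CCCCCC | intermediate
4 | (2R)-1-(benzyloxy)dec-4-yn-2-ol | c1ccccc1COC[C@H](O)CC#CCCCCC | intermediate
5 | (2R,4Z)-1-(benzyloxy)dec-4-en-2-ol | c1ccccc1COC[C@H](O)C/C=C\CCCCC | intermediate
6 | (2R,4Z)-1-(benzyloxy)dec-4-en-2-yl tert-butyl carbonate | c1ccccc1COC[C@H](OC(=O)OC(C)(C)C)C/C=C\CCCCC | intermediate
7 | (4R,6S)-4-[(benzyloxy)methyl]-2-tert-butoxy-6-[(1S)-1-iodohexyl]-1,3-dioxan-2-ylium bromide | c1ccccc1COC[C@H]1C[C@@H]([C@@H](I)CCCCC)O[C+](OC(C)(C)C)O1.[Br-] | intermediate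
8 | (4R,6S)-4-[(benzyloxy)methyl]-6-[(1S)-1-iodohexyl]-1,3-dioxan-2-one | c1ccccc1COC[C@H]1C[C@@H]([C@@H](I)CCCCC)OC(=O)O1 | intermediate
9 | (2R,4S,5S)-1-(benzyloxy)-5-iododecane-2,4-diol | c1ccccc1COC[C@H](O)C[C@H](O)[C@@H](I)CCCCC | intermediate
10 | (2R)-1-(benzyloxy)-3-[(2S,3R)-3-pentyloxiran-2-yl]propan-2-ol | c1ccccc1COC[C@H](O)C[C@@H]1O[C@@H]1CCCCC | intermediate
11 | (2S,3S,5R)-5-[(benzyloxy)methyl]-2-pentyloxolan-3-ol | c1ccccc1COC[C@H]1C[C@H](O)[C@H](CCCCC)O1 | intermediate
12 | tert-butyl({(2S,3S,5R)-5-[(benzyloxy)methyl]-2-pentyloxolan-3-yl}oxy)dimethylsilane | c1ccccc1COC[C@H]1C[C@H](O[Si](C)(C)C(C)(C)C)[C@H](CCCCC)O1 | intermediate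
13 | [(2R,4S,5S)-4-{[tert-butyl(dimethyl)silyl]oxy}-5-pentyloxolan-2-yl]methanol | OC[C@H]1C[C@H](O[Si](C)(C)C(C)(C)C)[C@H](CCCCC)O1 | intermediate
14 | (2R,4S,5S)-4-{[tert-butyl(dimethyl)silyl]oxy}-5-pentyloxolane-2-carbaldehyde | O=C[C@H]1C[C@H](O[Si](C)(C)C(C)(C)C)[C@H](CCCCC)O1 | intermediate
15 | 9-bromonon-1-ene | C=CCCCCCCCBr | starting material
16 | non-8-en-1-ylmagnesium bromide | C=CCCCCCCC[Mg]Br | intermediate
17 | (1R)-1-[(2R,4S,5S)-4-{[tert-butyl(dimethyl)silyl]oxy}-5-pentyloxolan-2-yl]dec-9-en-1-ol | C=CCCCCCCC[C@@H](O)[C@H]1C[C@H](O[Si](C)(C)C(C)(C)C)[C@H](CCCCC)O1 | intermediate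
18 | dodecanoyl chloride (lauroyl chloride) | CCCCCCCCCCCC(=O)Cl | starting material
19 | (1R)-1-[(2R,4S,5S)-4-{[tert-butyl(dimethyl)silyl]oxy}-5-pentyloxolan-2-yl]dec-9-en-1-yl dodecanoate | C=CCCCCCCC[C@@H](OC(=O)CCCCCCCCCCC)[C@H]1C[C@H](O[Si](C)(C)C(C)(C)C)[C@H](CCCCC)O1 | intermediate
20 | (1R)-1-[(2R,4S,5S)-4-hydroxy-5-pentyloxolan-2-yl]dec-9-en-1-yl dodecanoate | C=CCCCCCCC[C@@H](OC(=O)CCCCCCCCCCC)[C@H]1C[C@H](O)[C@H](CCCCC)O1 | target

**Step count**

Total: 13 steps. Longest linear sequence: 12 steps (steps 1–9 and 11–13, from compound 1); step 10 is the one-step side branch.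

**Steps most likely to fail**

Step 11. The facial selectivity at C10 may be poor if addition through the non-chelated Felkin–Anh conformer competes with the magnesium chelate, and the α-alkoxy aldehyde may partly epimerise at C9 by enolisation before it is consumed. The fallback sets out from the crude carbinol of step 11 (compound 17 in whatever epimer ratio) and comes back at 17. The carbinol is oxidised with Dess–Martin periodinane to the ketone 1-[(2R,4S,5S)-4-{[tert-butyl(dimethyl)silyl]oxy}-5-pentyloxolan-2-yl]dec-9-en-1-one F4. This is reduced with LiBH(s-Bu)3 in THF at −78 °C. With the bulky hydride the polar Felkin–Anh arrangement, in which the ring C9–O bond lies antiperiplanar to the incoming hydride, should give the (10R) threo carbinol 17, so C10 is then set by reagent approach to a ketone and no longer by chelation.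

Step 6. The activated epoxide may be opened in the wrong way: the dialkyl epoxide has no electronic bias toward C6, so attack at C7 by the C10 benzyl ether oxygen (5-exo, with loss of benzyl) or intermolecular opening may overtake the 5-endo closure. The fallback sets out from iodocarbonate 8 and comes back at 11; it closes the same O9–C6 bond by a 5-exo iodoetherification instead of an epoxide opening. Dehydroiodination of 8 with DBU in toluene at 80 °C should give the allylic carbonate (4R,6S)-4-[(benzyloxy)methyl]-6-[(1E)-hex-1-en-1-yl]-1,3-dioxan-2-one F1. Treatment with K2CO3 in MeOH frees the syn-diol (2R,4S,5E)-1-(benzyloxy)dec-5-ene-2,4-diol F2. Iodine with NaHCO3 in MeCN at 0 °C then lets O9 attack C6 of the C5=C6 iodonium in the 5-exo mode; the free allylic C7 hydroxyl is known to direct such closures of 4-pentene-1,3-diols to the 2,3-cis oxolane, and this should give (2R,3S,5R)-5-[(benzyloxy)methyl]-2-[(1S)-1-iodopentyl]oxolan-3-ol F3. Radical deiodination with Bu3SnH and AIBN in toluene at 80 °C turns the iodopentyl group into pentyl and gives 11.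

Step 4. The 1,3-syn facial selectivity may erode if the iodonium is captured before it equilibrates, and the iodonium may be trapped by bromide or by the benzyl ether oxygen instead of the carbonate. The fallback sets out from the Z-homoallylic alcohol 5 and comes back at the epoxy alcohol 10; it makes no new compound (F0). Hydroxyl-directed epoxidation with VO(acac)2 (cat.) and t-BuOOH in CH2Cl2 at 0 °C to rt proceeds through a chair-like vanadate ester in which the C9 substituent is equatorial. For Z-homoallylic alcohols this should deliver the oxygen syn to the C9 hydroxyl and give 10 directly, with the cis-epoxide geometry fixed by the Z alkene. Steps 3 to 5 are then bypassed.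

**Further compounds**

F0 | step 4 | none | none
F1 | step 6 | (4R,6S)-4-[(benzyloxy)methyl]-6-[(1E)-hex-1-en-1-yl]-1,3-dioxan-2-one | c1ccccc1COC[C@H]1C[C@@H](/C=C/CCCC)OC(=O)O1
F2 | step 6 | (2R,4S,5E)-1-(benzyloxy)dec-5-ene-2,4-diol | c1ccccc1COC[C@H](O)C[C@H](O)/C=C/CCCC
F3 | step 6 | (2R,3S,5R)-5-[(benzyloxy)methyl]-2-[(1S)-1-iodopentyl]oxolan-3-ol | c1ccccc1COC[C@H]1C[C@H](O)[C@H]([C@@H](I)CCCC)O1
F4 | step 11 | 1-[(2R,4S,5S)-4-{[tert-butyl(dimethyl)silyl]oxy}-5-pentyloxolan-2-yl]dec-9-en-1-one | C=CCCCCCCCC(=O)[C@H]1C[C@H](O[Si](C)(C)C(C)(C)C)[C@H](CCCCC)O1
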